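Partner is what we count: each turnover, whether catalyst intermediate A gives target or catalyst intermediate B gives second product, takes one partner, so we treat it as the limiting reagent and ask what fraction of its charge comes out as target.

* the flask that ends with the higher amount of target, in percent of the starting material charged, or "neither" when 2 percentage points or less lies between them (red / ochre / neither)
* final target, as a percentage of the starting material charged, in red
* final target, as a percentage of the starting material charged, in ochre

| flask | starting material | second substrate | partner | free catalyst | impurity | remark | time |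
|---|---|---|---|---|---|---|---|
| Monday's | 0.0020 M | 2 equiv | 0.19 equiv | 2.4 mol% | 11 µM | run made earlier |  |
| Saturday's | 0.0020 M | 2 equiv | 0.28 equiv | 2.4 mol% | 11 µM | run made earlier |  |
| Sunday's | 0.0020 M | 2 equiv | 0.72 equiv | 2.4 mol% | 11 µM | run made earlier |  |
| Wednesday's | 0.0020 M | 2 equiv | 0.60 equiv | 2.6 mol% | 11 µM | run made earlier |  |
| red | 0.0020 M | 2.00 equiv | 0.150 equiv | 4 mol% | 11 µM |  | 4.0 min |
| ochre | 0.0020 M | 2.00 equiv | 0.600 equiv | 2.4 mol% | 11 µM |  | 4.0 min |

| run | time / s | target / % | starting material / % |
|---|---|---|---|
| Monday's | 10.0 | 3 | 98 |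
| Monday's | 20.0 | 2 | 98 |
| Monday's | 30.0 | 2 | 96 |
| Monday's | 60.0 | 3 | 101 |
| Monday's | 120 | 6 | 96 |
| Saturday's | 10.0 | 4 | 100 |
| Saturday's | 20.0 | 4 | 97 |
| Saturday's | 30.0 | 7 | 98 |
| Saturday's | 60.0 | 6 | 98 |
| Saturday's | 120 | 8 | 94 |
| Sunday's | 25.0 | 15 | 80 |
| Sunday's | 50.0 | 26 | 76 |
| Sunday's | 80.0 | 27 | 74 |
| Sunday's | 90.0 | 25 | 70 |
| Sunday's | 120 | 31 | 69 |
| Wednesday's | 10.0 | 12 | 93 |
| Wednesday's | 30.0 | 15 | 84 |
| Wednesday's | 60.0 | 18 | 79 |
| Wednesday's | 80.0 | 22 | 76 |
| Wednesday's | 120 | 24 | 77 |

(scatter of a reading: 2 percentage points)

1. Wednesday's last reading, 24 % of target on 0.60 equiv of partner, gives 0.400, which we carry as the partner share, the final target over the partner charged, both as fractions of the starting material charged; Sunday's last reading gives 0.431.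
2. We let that reading stand for the end, since Wednesday's target moved from 22 % at 80.0 s to 24 % at 120 s, a step of 2 percentage points, the scatter of one reading, and the asked time is twice that last reading.
3. Ochre has Wednesday's partner charge, with 2.4 mol% of free catalyst against 2.6 mol%, so the share gives 24.0 % in ochre, and the same share gives 6.00 % in red.
4. The weak link is red's number, since that share was read at a large partner charge; Monday's and Saturday's last readings, pooled, give 0.298, lower though noisy on so little target, so we reforge red to 4.47 % and commit to ochre.

The forecast also says ochre, with 26 % (21 % to 32 %) in ochre and 6.5 % (3.5 % to 11 %) in red, both above ours, and it starts from the same run: “Ochre nearly repeats Wednesday's run with slightly less catalyst.”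

The flask gives ochre, with 22.2 % in ochre and 3.23 % in red, just below the forecast's low end.

    starting material + free catalyst ⇌ catalyst intermediate A (K = 1200 M⁻¹, k = 19000 M⁻¹ s⁻¹)
    partner + catalyst intermediate A → free catalyst + target (k = 760 M⁻¹ s⁻¹)
    second substrate + free catalyst ⇌ catalyst intermediate B (K = 10000 M⁻¹, k = 430 M⁻¹ s⁻¹)
    partner + catalyst intermediate B → free catalyst + second product (k = 720 M⁻¹ s⁻¹)
    free catalyst + impurity → spent catalyst A (k = 1.50 × 10⁶ M⁻¹ s⁻¹)
    free catalyst → spent catalyst B (k = 0.0110 s⁻¹)

Ochre's partner share comes to 0.370, with partner down to 0.616 % of its own charge at 4.00 min. Struck from ochre, the reaction of second substrate with free catalyst, both ways, lifts target to 54.6 %, and the back reaction of catalyst intermediate A, struck instead, lifts it to 56.8 %, so these two acting together are a part of why ochre's share stays low. Between the flasks, the difference in partner is the largest single effect on red's target, and no more than that: red charged with ochre's partner ends at 22.6 % against 3.23 %.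

On the neighbour of ochre charged with 2.40 equiv of partner, the carried share gives 96.0 %; that flask gives 96.1 %, with 10 % of its partner left.

The runs stem from a simulated flask from invented constants; the scatter is artificial.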